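**Assumption:** the target (3,5-dihydroxy-7-methoxy-8-butanoyloxyflavone) has no stereocentre and is achiral, so there is no enantiomer to control; transient stereocentres in non-isolated intermediates are racemic and are destroyed again.

## Retrosynthetic overview

1. Target ⇐ hydrogenolysis of a 3-O-benzyl ether ⇐ 8-O-butanoylation of 3-benzyloxy-5,8-dihydroxy-7-methoxyflavone (the 5-OH is chelated to the C4 carbonyl and stays free).
2. The 5,8-hydroquinone ⇐ 7-methoxyflavone-5,8-quinone ⇐ oxidative demethylation of 3-benzyloxy-5,7,8-trimethoxyflavone, which sets the 8-oxygen apart from the 7-OMe.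
3. Flavonol ⇐ C3-hydroxylation of 5,7,8-trimethoxyflavone ⇐ oxidative cyclisation of a 2'-hydroxychalcone (ring C is formed last; rings A and B are bought as arenes).
4. Chalcone ⇐ Claisen–Schmidt aldol condensation of 2-hydroxy-3,4,6-trimethoxyacetophenone with benzaldehyde (key C–C bond).
5. Acetophenone ⇐ Friedel–Crafts acetylation with ortho-demethylation of 1,2,3,5-tetramethoxybenzene ⇐ 3,4,5-trimethoxyphenol.

## Route

Step 1
Reactants: 1 3,4,5-trimethoxyphenol
Product: 2 1,2,3,5-tetramethoxybenzene
Conditions: MeI (1.5 equiv), K2CO3 (2 equiv), acetone, reflux, 12 h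
Reagents that add atoms: iodomethane, CI
Why: Williamson ether synthesis on an unhindered phenoxide gives the symmetrical tetramethyl ether cleanly.

Step 2
Reactants: 2 1,2,3,5-tetramethoxybenzene
Product: 4 2-hydroxy-3,4,6-trimethoxyacetophenone, via 2,3,4,6-tetramethoxyacetophenone 3 (not isolated)
Conditions: AcCl (1.2 equiv), AlCl3 (2.5 equiv), Et2O, 0 °C → reflux, 4 h; then ice/2 M HCl
Reagents that add atoms: acetyl chloride, CC(Cl)=O
Why: Friedel–Crafts acylation can only occur at the two equivalent free ring positions, and AlCl3 chelated to the new ketone then cleaves the ortho methoxy group that is flanked on both sides (twisted out of plane, most basic), giving the 2-hydroxy isomer.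

Step 3
Reactants: 4 2-hydroxy-3,4,6-trimethoxyacetophenone; 5 benzaldehyde
Product: 7 (E)-2'-hydroxy-3',4',6'-trimethoxychalcone, via racemic beta-hydroxy ketone aldol adduct 6 (not isolated)
Conditions: PhCHO (1.2 equiv), 50% aq KOH, EtOH, rt, 48 h; then cold 2 M HCl
Reagents that add atoms: none
Why: Claisen–Schmidt crossed aldol condensation of the methyl ketone enolate with a non-enolisable aldehyde, followed by E1cB dehydration to the conjugated E-enone; the adduct's stereocentre is lost on dehydration.

Step 4
Reactants: 7 (E)-2'-hydroxy-3',4',6'-trimethoxychalcone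
Product: 9 5,7,8-trimethoxyflavone, via racemic 5,7,8-trimethoxyflavanone 8 (not isolated)
Conditions: I2 (10 mol%), DMSO, 130 °C, 2 h; then aq Na2S2O3
Reagents that add atoms: none
Why: I2/DMSO oxidative cyclisation (oxa-Michael ring closure, then iodination and loss of HI, with DMSO reoxidising HI) is a dependable chalcone-to-flavone method that is insensitive to the 6'-methoxy group; the flavanone stereocentre is erased by dehydrogenation.

Step 5
Reactants: 9 5,7,8-trimethoxyflavone
Product: 11 3-hydroxy-5,7,8-trimethoxyflavone, via racemic 5,7,8-trimethoxyflavone 2,3-epoxide 10 (not isolated)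
Conditions: DMDO (about 0.07 M in acetone, 3 equiv in portions), CH2Cl2, 0 °C → rt, 24 h; evaporate; then p-TsOH·H2O (10 mol%), CH2Cl2, rt, 1 h
Reagents that add atoms: dimethyldioxirane, CC1(C)OO1
Why: Dioxirane epoxidation of the enol-ether-like C2=C3 bond followed by acid-catalysed epoxide opening and tautomerisation gives the flavonol without the aurone problem of direct chalcone oxidation; the epoxide stereocentres disappear on aromatisation.

Step 6
Reactants: 11 3-hydroxy-5,7,8-trimethoxyflavone
Product: 12 3-(benzyloxy)-5,7,8-trimethoxyflavone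
Conditions: BnBr (1.3 equiv), K2CO3 (2 equiv), DMF, 50 °C, 4 h
Reagents that add atoms: benzyl bromide, BrCc1ccccc1
Why: Williamson benzylation of the only free (acidic, enolic) hydroxyl protects the oxidation-sensitive 3-OH as a group that is later removed by hydrogenolysis.

Step 7
Reactants: 12 3-(benzyloxy)-5,7,8-trimethoxyflavone
Product: 13 3-(benzyloxy)-7-methoxy-2-phenyl-4H-chromene-4,5,8-trione
Conditions: (NH4)2Ce(NO3)6 (2.5 equiv), MeCN/H2O 3:1, 0 °C, 20 min
Reagents that add atoms: water, O
Why: Oxidative demethylation of a para-dimethoxyarene by tetravalent cerium gives the para-quinone across C5/C8 (water attacks the ring carbons and the two methyl ethers leave as methanol), so the 7-OMe, which has no para oxygen partner, is kept.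

Step 8
Reactants: 13 3-(benzyloxy)-7-methoxy-2-phenyl-4H-chromene-4,5,8-trione
Product: 14 3-(benzyloxy)-5,8-dihydroxy-7-methoxyflavone
Conditions: Na2S2O4 (3 equiv), EtOAc/H2O, rt, 15 min, under N2
Reagents that add atoms: none
Why: Dithionite reduction of a quinone to its hydroquinone is fast and touches neither the benzyl ether nor the chromone.

Step 9
Reactants: 14 3-(benzyloxy)-5,8-dihydroxy-7-methoxyflavone
Product: 15 3-(benzyloxy)-5-hydroxy-7-methoxy-4-oxo-2-phenyl-4H-chromen-8-yl butanoate
Conditions: butanoyl chloride (1.05 equiv), pyridine (3 equiv), CH2Cl2, −20 → 0 °C, N2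
Reagents that add atoms: butanoyl chloride, CCCC(Cl)=O
Why: Chemoselective Einhorn-type O-acylation: the free 8-OH reacts with the acylpyridinium, while the 5-OH is locked in a strong hydrogen bond to the C4 carbonyl and is not acylated by one equivalent at low temperature.

Step 10
Reactants: 15 3-(benzyloxy)-5-hydroxy-7-methoxy-4-oxo-2-phenyl-4H-chromen-8-yl butanoate
Product: 16 3,5-dihydroxy-7-methoxy-4-oxo-2-phenyl-4H-chromen-8-yl butanoate (target)
Conditions: H2 (1 atm), 10% Pd/C, EtOAc, rt, 1–2 h
Reagents that add atoms: none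
Why: Catalytic hydrogenolysis removes the benzyl ether under neutral, non-nucleophilic conditions that leave the aryl butanoate, the chromone C=C and the carbonyl intact.

## Compound list

1 | 3,4,5-trimethoxyphenol | COc1cc(O)cc(OC)c1OC | starting material
2 | 1,2,3,5-tetramethoxybenzene | COc1cc(OC)cc(OC)c1OC | intermediate
3 | 1-(2,3,4,6-tetramethoxyphenyl)ethan-1-one (2,3,4,6-tetramethoxyacetophenone) | CC(=O)c1c(OC)cc(OC)c(OC)c1OC | intermediate (not isolated)
4 | 1-(2-hydroxy-3,4,6-trimethoxyphenyl)ethan-1-one (2-hydroxy-3,4,6-trimethoxyacetophenone) | CC(=O)c1c(OC)cc(OC)c(OC)c1O | intermediate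
5 | benzaldehyde | O=Cc1ccccc1 | starting material
6 | rac-3-hydroxy-1-(2-hydroxy-3,4,6-trimethoxyphenyl)-3-phenylpropan-1-one (racemate, one stereocentre) | COc1cc(OC)c(C(=O)CC(O)c2ccccc2)c(O)c1OC | intermediate (not isolated)
7 | (E)-1-(2-hydroxy-3,4,6-trimethoxyphenyl)-3-phenylprop-2-en-1-one | COc1cc(OC)c(C(=O)/C=C/c2ccccc2)c(O)c1OC | intermediate
8 | rac-5,7,8-trimethoxy-2-phenylchroman-4-one (racemate, one stereocentre) | COc1cc(OC)c2C(=O)CC(c3ccccc3)Oc2c1OC | intermediate (not isolated)
9 | 5,7,8-trimethoxy-2-phenyl-4H-chromen-4-one | COc1cc(OC)c2c(=O)cc(-c3ccccc3)oc2c1OC | intermediate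
10 | rac-2,3-epoxy-5,7,8-trimethoxy-2-phenylchroman-4-one (racemate, one enantiomer drawn, cis ring fusion) | COc1cc(OC)c2C(=O)[C@@H]3O[C@]3(c3ccccc3)Oc2c1OC | intermediate (not isolated)
11 | 3-hydroxy-5,7,8-trimethoxy-2-phenyl-4H-chromen-4-one | COc1cc(OC)c2c(=O)c(O)c(-c3ccccc3)oc2c1OC | intermediate
12 | 3-(benzyloxy)-5,7,8-trimethoxy-2-phenyl-4H-chromen-4-one | COc1cc(OC)c2c(=O)c(OCc3ccccc3)c(-c3ccccc3)oc2c1OC | intermediate
13 | 3-(benzyloxy)-7-methoxy-2-phenyl-4H-chromene-4,5,8-trione | COC1=CC(=O)C2=C(C1=O)OC(c1ccccc1)=C(OCc1ccccc1)C2=O | intermediate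
14 | 3-(benzyloxy)-5,8-dihydroxy-7-methoxy-2-phenyl-4H-chromen-4-one | COc1cc(O)c2c(=O)c(OCc3ccccc3)c(-c3ccccc3)oc2c1O | intermediate
15 | 3-(benzyloxy)-5-hydroxy-7-methoxy-4-oxo-2-phenyl-4H-chromen-8-yl butanoate | CCCC(=O)Oc1c(OC)cc(O)c2c(=O)c(OCc3ccccc3)c(-c3ccccc3)oc12 | intermediate
16 | 3,5-dihydroxy-7-methoxy-4-oxo-2-phenyl-4H-chromen-8-yl butanoate (achiral) | CCCC(=O)Oc1c(OC)cc(O)c2c(=O)c(O)c(-c3ccccc3)oc12 | target

## Step count and risks

Total step count: 10. Longest linear sequence: 10 steps (1 → 16); benzaldehyde 5 enters at step 3.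

Steps most likely to fail:

**Step 7** (oxidative demethylation with (NH4)2Ce(NO3)6). The oxidant could attack the benzyloxy enol ether or give over-oxidation. The fallback sets out from 11 and comes back at 13, bypassing step 6. It oxidises a para-methoxyphenol with PhI(OAc)2 instead of oxidising the diether by electron transfer. AlCl3 in dry MeCN (rt → 50 °C) cleaves only the 5-OMe peri to the carbonyl and gives 3,5-dihydroxy-7,8-dimethoxyflavone F3. BnBr (1.1 equiv) with K2CO3 in acetone then benzylates the 3-OH in preference to the chelated 5-OH and gives 3-(benzyloxy)-5-hydroxy-7,8-dimethoxyflavone F4. PhI(OAc)2 in MeCN/H2O at 0 °C converts this phenol into quinone 13 with loss of methanol.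

**Step 5** (DMDO epoxidation and isomerisation). Epoxidation of the electron-poor chromone double bond may be slow or incomplete. The fallback sets out from 9 and comes back at 11. It uses deprotonation, borylation and oxidation instead of electrophilic oxygen transfer. LiN(iPr)2 in THF at −78 °C removes the C3 proton to give 3-lithio-5,7,8-trimethoxyflavone F1. B(OMe)3 traps it as dimethyl (5,7,8-trimethoxy-4-oxo-2-phenyl-4H-chromen-3-yl)boronate F2. H2O2/AcOH in the same flask oxidises the C–B bond to give 11.

**Step 9** (selective 8-O-acylation). The risks are air oxidation of the hydroquinone under basic conditions and some 5-O-acylation. The fallback sets out from 14 and comes back at 15. It masks the 5-OH as a boron chelate under acidic conditions, by analogy with the classical boric acid/anhydride partial acylation of peri-hydroxy carbonyl compounds. Heating 14 with B(OH)3 (1.2 equiv) in butanoic anhydride at 60 °C ties the 5-O and the C4 carbonyl into a chelate while the anhydride acylates the 8-OH. This gives the bis(butanoyloxy)boron 4-oxo/5-olate chelate of 3-(benzyloxy)-8-(butanoyloxy)-7-methoxyflavone F5. Stirring with ice-water/THF hydrolyses the chelate to 15.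

## Further compounds

F1 | step 5 | 3-lithio-5,7,8-trimethoxyflavone | [Li]c1c(-c2ccccc2)oc2c(OC)c(OC)cc(OC)c2c1=O
F2 | step 5 | dimethyl (5,7,8-trimethoxy-4-oxo-2-phenyl-4H-chromen-3-yl)boronate | COB(OC)c1c(-c2ccccc2)oc2c(OC)c(OC)cc(OC)c2c1=O
F3 | step 7 | 3,5-dihydroxy-7,8-dimethoxyflavone | COc1cc(O)c2c(=O)c(O)c(-c3ccccc3)oc2c1OC
F4 | step 7 | 3-(benzyloxy)-5-hydroxy-7,8-dimethoxyflavone | COc1cc(O)c2c(=O)c(OCc3ccccc3)c(-c3ccccc3)oc2c1OC
F5 | step 9 | bis(butanoyloxy)boron 4-oxo/5-olate chelate of 3-(benzyloxy)-8-(butanoyloxy)-7-methoxyflavone | CCCC(=O)Oc1c(OC)cc2O[B-](OC(=O)CCC)(OC(=O)CCC)[O+]=C3C(OCc4ccccc4)=C(c4ccccc4)Oc1c23
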